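**Plan**

1. Numbering: ring A = C1 (ketone-bearing), C2 (OMe), C3 (Cl), C4 (Me), C5 (Br), C6 (OH); ring B = C1′ (ketone-bearing), C2′ (CHO), C3′ and C5′ (OH), C6′ (prenyl).
2. Retrosynthesis: the ketone goes back to a silyl-protected carbinol, CHO to a dioxolane and the ring B phenols to MOM ethers. Ring A is then cut at C1–C6, C2–C3 and C5–C6 into 4-bromo-2-chloro-3-methylcyclobutenone and a methoxyalkyne, and the alkyne is cut between the triple bond and the carbinol carbon (methoxyacetylide + ring B aldehyde).
3. Enabling feature: C6–C1–C2 of ring A (OH, carbon substituent, OMe) is the ketene-carbonyl/alkyne/alkoxy-carbon triad of a vinylketene–ynol ether benzannulation, and C3–C4–C5 (Cl, Me, Br) is C2–C3–C4 of a dihalocyclobutenone, so the hexasubstituted ring needs no later substitution.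
4. Forward order: ring B comes from methyl 3,5-dihydroxybenzoate and is dressed (formyl, MOM, dioxolane, prenyl, ester to aldehyde). The alkyne chain is joined and silylated, and the cyclobutenone is made from propyne and dichloroketene. Ring A is the only ring formed, last, followed by desilylation, oxidation and acid unmasking.
5. Stereochemistry: the target has no stereocentre; C4 of the cyclobutenones and the carbinol carbon are carried as racemates and are erased by aromatisation and oxidation.

Key step: step 13

**Remarks**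

- Ar = 2-(1,3-dioxolan-2-yl)-3,5-bis(methoxymethoxy)-6-(3-methylbut-2-en-1-yl)phenyl.
- The carbinol is protected as its tert-butyldimethylsilyl ether, which is smaller than a triisopropylsilyl group and can be installed from the chloride without a silyl triflate.
- Assumption: methyl 3,5-dihydroxybenzoate, propyne (cylinder), trichloroacetyl chloride and 2-chloro-1,1-dimethoxyethane are taken as commercial.

**Route**

Step 1
Reactants: 1 propyne; 2 trichloroacetyl chloride
Product: 4 4,4-dichloro-3-methylcyclobut-2-en-1-one, via dichloroketene 3 (not isolated)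
Conditions: Zn–Cu couple, Et2O–DME, propyne (excess, dry-ice condenser), 0 °C to rt
Reagents that add atoms: none
Why: Zinc removes two chlorines from 2 to give dichloroketene 3, which undergoes a thermal (2+2) ketene–alkyne cycloaddition in which the ketene carbonyl carbon bonds to the terminal alkyne carbon, so that methyl ends at C3 next to the CCl2 carbon, while DME ties up ZnCl2 and keeps the kinetic 4,4-dichloride from rearranging.

Step 2
Reactants: 4 4,4-dichloro-3-methylcyclobut-2-en-1-one
Product: 5 rac-2,4-dichloro-3-methylcyclobut-2-en-1-one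
Conditions: ZnCl2 (10 mol %), Et2O, rt
Reagents that add atoms: none
Why: Lewis-acid-assisted ionisation of one allylic chloride and return of chloride to the other allyl terminus (1,3-chloride shift, the allylic rearrangement typical of 4,4-dichlorocyclobutenones) should give the more stable 2,4-dichloride with a conjugated vinylic chlorine, C4 becoming a racemic stereocentre.

Step 3
Reactants: 5 rac-2,4-dichloro-3-methylcyclobut-2-en-1-one
Product: 6 rac-4-bromo-2-chloro-3-methylcyclobut-2-en-1-one
Conditions: LiBr (5 equiv), acetone, rt, dark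
Reagents that add atoms: lithium bromide, [Li+].[Br-]
Why: Finkelstein halide exchange, in which the C4 chloride (allylic and alpha to the carbonyl group) is displaced by bromide in an SN2 reaction pushed by excess LiBr, whereas the vinylic C2 chloride cannot react.

Step 4
Reactants: 7 methyl 3,5-dihydroxybenzoate
Product: 9 methyl 2-formyl-3,5-dihydroxybenzoate, via iminium chloride 8 (not isolated)
Conditions: POCl3, DMF, MeCN, 0 °C to rt; then H2O, 50 °C
Reagents that add atoms: N,N-dimethylformamide, CN(C)C=O; water, O
Why: Vilsmeier–Haack formylation of the resorcinol ring should occur ortho to one hydroxyl and para to the other (C2) and not at the doubly flanked C4, as is general for 5-substituted resorcinols, and the iminium salt 8 is hydrolysed on warming with water.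

Step 5
Reactants: 9 methyl 2-formyl-3,5-dihydroxybenzoate
Product: 10 methyl 2-formyl-3,5-bis(methoxymethoxy)benzoate
Conditions: MOMCl (3 equiv), iPr2NEt (4 equiv), CH2Cl2, 0 °C to 40 °C
Reagents that add atoms: chloromethyl methyl ether, COCCl
Why: Williamson-type O-alkylation of both phenols, with excess reagent and gentle heating because the hydroxyl ortho to the formyl group is hydrogen bonded.

Step 6
Reactants: 10 methyl 2-formyl-3,5-bis(methoxymethoxy)benzoate
Product: 11 methyl 2-(1,3-dioxolan-2-yl)-3,5-bis(methoxymethoxy)benzoate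
Conditions: (Me3SiOCH2)2, Me3SiOSO2CF3 (2 mol %), CH2Cl2, −78 to −20 °C; then pyridine
Reagents that add atoms: 1,2-bis(trimethylsilyloxy)ethane, C[Si](C)(C)OCCO[Si](C)(C)C
Why: Noyori acetalisation, in which catalytic silyl triflate activates the aldehyde toward the bis-silyl ether of ethylene glycol at low temperature under aprotic conditions, so that the MOM ethers and the neighbouring ester should remain untouched.

Step 7
Reactants: 11 methyl 2-(1,3-dioxolan-2-yl)-3,5-bis(methoxymethoxy)benzoate
Product: 12 methyl 2-bromo-6-(1,3-dioxolan-2-yl)-3,5-bis(methoxymethoxy)benzoate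
Conditions: NBS (1.05 equiv), DMF, 0 °C to rt, dark
Reagents that add atoms: N-bromosuccinimide, O=C1CCC(=O)N1Br
Why: Electrophilic aromatic bromination should go to the free position that is para to one MOM ether and ortho to the other (C6), the position between the two MOM ethers being more hindered, and NBS in DMF needs no acid that would endanger the acetals.

Step 8
Reactants: 12 methyl 2-bromo-6-(1,3-dioxolan-2-yl)-3,5-bis(methoxymethoxy)benzoate
Product: 13 methyl 2-(1,3-dioxolan-2-yl)-3,5-bis(methoxymethoxy)-6-(3-methylbut-2-en-1-yl)benzoate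
Conditions: Bu3SnCH2CH=CMe2 (1.3 equiv), Pd(PPh3)4 (5 mol %), DMF, 90 °C
Reagents that add atoms: tributyl(3-methylbut-2-en-1-yl)stannane, CCCC[Sn](CCCC)(CCCC)CC=C(C)C
Why: Stille cross-coupling under zerovalent palladium catalysis, in which reductive elimination from the less substituted allyl terminus next to a di-ortho-substituted aryl group should give the linear prenyl arene, with ester, acetal and MOM groups inert.

Step 9
Reactants: 13 methyl 2-(1,3-dioxolan-2-yl)-3,5-bis(methoxymethoxy)-6-(3-methylbut-2-en-1-yl)benzoate
Product: 14 [2-(1,3-dioxolan-2-yl)-3,5-bis(methoxymethoxy)-6-(3-methylbut-2-en-1-yl)phenyl]methanol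
Conditions: LiAlH4, THF, 0 °C; then H2O, aq NaOH
Reagents that add atoms: none
Why: Hydride reduction of the hindered aryl ester to the benzylic alcohol, to which the acetal, the MOM ethers and the trisubstituted alkene are inert.

Step 10
Reactants: 14 [2-(1,3-dioxolan-2-yl)-3,5-bis(methoxymethoxy)-6-(3-methylbut-2-en-1-yl)phenyl]methanol
Product: 15 2-(1,3-dioxolan-2-yl)-3,5-bis(methoxymethoxy)-6-(3-methylbut-2-en-1-yl)benzaldehyde
Conditions: activated MnO2 (excess), CH2Cl2, rt
Reagents that add atoms: none
Why: Neutral heterogeneous MnO2 oxidation is selective for the benzylic alcohol and spares the acid-labile acetal and MOM groups and the prenyl alkene.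

Step 11
Reactants: 15 2-(1,3-dioxolan-2-yl)-3,5-bis(methoxymethoxy)-6-(3-methylbut-2-en-1-yl)benzaldehyde; 16 2-chloro-1,1-dimethoxyethane
Product: 18 rac-1-Ar-3-methoxyprop-2-yn-1-ol, via lithium methoxyacetylide 17 (not isolated)
Conditions: Et2NH, n-BuLi (3 equiv each), THF, 0 °C; then 16, 0 °C; then 15, −78 °C; H2O
Reagents that add atoms: none
Why: Threefold action of LiNEt2 on 16 (two eliminations and one deprotonation) gives lithium methoxyacetylide 17, which adds 1,2 to the non-enolisable aldehyde to give the propargylic alcohol as a racemate, the new carbinol centre needing no control because it is oxidised later.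

Step 12
Reactants: 18 rac-1-Ar-3-methoxyprop-2-yn-1-ol
Product: 19 rac-tert-butyl[(1-Ar-3-methoxyprop-2-yn-1-yl)oxy]dimethylsilane
Conditions: TBSCl, imidazole, DMF, rt
Reagents that add atoms: tert-butyldimethylsilyl chloride, CC(C)(C)[Si](C)(C)Cl
Why: Standard silylation of a secondary alcohol under buffered, non-acidic conditions, chosen because the ynol ether carbinol is prone to acid-induced Meyer–Schuster rearrangement.

Step 13
Reactants: 6 rac-4-bromo-2-chloro-3-methylcyclobut-2-en-1-one; 19 rac-tert-butyl[(1-Ar-3-methoxyprop-2-yn-1-yl)oxy]dimethylsilane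
Product: 24 rac-2-bromo-6-{Ar[(tert-butyldimethylsilyl)oxy]methyl}-4-chloro-5-methoxy-3-methylphenol, via chloro(vinyl)ketene 20 (not isolated), via vinylcyclobutenone 21 (not isolated), via dienylketene 22 (not isolated), via cyclohexadienone 23 (not isolated)
Conditions: toluene, 80 °C then 110 °C, sealed tube, 6 (1.5 equiv) added in two portions
Reagents that add atoms: none
Why: Heating opens 6 by four-electron conrotatory cleavage of its C1–C4 bond, bromine rotating outward, to the chloro(vinyl)ketene 20, whose electrophilic carbonyl carbon is attacked by the methoxy-remote alkyne carbon of 19 in a (2+2) cycloaddition that forms the ring A bonds C1–C6 and C2–C3 and gives vinylcyclobutenone 21. Compound 21 reopens to dienylketene 22, and ring A closes by six-electron disrotatory electrocyclisation that makes the C5–C6 bond, after which dienone 23 tautomerises irreversibly to phenol 24. The closest known reaction is the Danheiser benzannulation of cyclobutenones with alkoxyalkynes. No stereocentre is created: the carbinol centre of 19 is carried through as the racemate and the C4 centre of 6 is lost on aromatisation. The selectivity needed is the orientation of the cycloaddition, which the polarisation of the ynol ether secures (nucleophilic at the carbon bearing the carbinol), so that the carbinol carbon ends between OH and OMe; the ynol ether is also far more nucleophilic than the prenyl alkene, and the bulky carbinol substituent meets the unhindered carbonyl terminus of the ketene.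

Step 14
Reactants: 24 rac-2-bromo-6-{Ar[(tert-butyldimethylsilyl)oxy]methyl}-4-chloro-5-methoxy-3-methylphenol
Product: 25 rac-2-bromo-4-chloro-6-[Ar(hydroxy)methyl]-5-methoxy-3-methylphenol
Conditions: Bu4NF (1.1 equiv), THF, 0 °C; H2O
Reagents that add atoms: none
Why: Fluoride-induced desilylation driven by the strong Si–F bond, to which MOM ethers, dioxolane, aryl halides and the alkene are inert.

Step 15
Reactants: 25 rac-2-bromo-4-chloro-6-[Ar(hydroxy)methyl]-5-methoxy-3-methylphenol
Product: 26 (3-bromo-5-chloro-2-hydroxy-6-methoxy-4-methylphenyl)(Ar)methanone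
Conditions: activated MnO2 (excess), CH2Cl2, rt
Reagents that add atoms: none
Why: MnO2 oxidation of the doubly benzylic secondary alcohol to the diaryl ketone, a neutral oxidation that should tolerate the free, fully substituted phenol, which ends hydrogen bonded to the new carbonyl group.

Step 16
Reactants: 26 (3-bromo-5-chloro-2-hydroxy-6-methoxy-4-methylphenyl)(Ar)methanone
Product: 27 Pestalone G, 2-(3-bromo-5-chloro-2-hydroxy-6-methoxy-4-methylbenzoyl)-4,6-dihydroxy-3-(3-methylbut-2-en-1-yl)benzaldehyde
Conditions: HCl (3 M aq), THF, 40 °C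
Reagents that add atoms: water, O
Why: Acid-catalysed acetal hydrolysis should cleave the dioxolane and both aryl MOM ethers in one operation, under conditions mild enough that the prenyl alkene is neither hydrated nor cyclised onto the neighbouring phenol.

**Compound list**

1 | propyne | CC#C | starting material
2 | trichloroacetyl chloride | ClC(=O)C(Cl)(Cl)Cl | starting material
3 | dichloroketene | ClC(Cl)=C=O | intermediate
4 | 4,4-dichloro-3-methylcyclobut-2-en-1-one | O=C1C=C(C)C1(Cl)Cl | intermediate
5 | rac-2,4-dichloro-3-methylcyclobut-2-en-1-one | O=C1C(Cl)=C(C)C1Cl | intermediate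
6 | rac-4-bromo-2-chloro-3-methylcyclobut-2-en-1-one | O=C1C(Cl)=C(C)C1Br | intermediate
7 | methyl 3,5-dihydroxybenzoate | COC(=O)c1cc(O)cc(O)c1 | starting material
8 | {[2,4-dihydroxy-6-(methoxycarbonyl)phenyl]methylidene}dimethylammonium chloride | COC(=O)c1cc(O)cc(O)c1C=[N+](C)C.[Cl-] | intermediate
9 | methyl 2-formyl-3,5-dihydroxybenzoate | COC(=O)c1cc(O)cc(O)c1C=O | intermediate
10 | methyl 2-formyl-3,5-bis(methoxymethoxy)benzoate | COC(=O)c1cc(OCOC)cc(OCOC)c1C=O | intermediate
11 | methyl 2-(1,3-dioxolan-2-yl)-3,5-bis(methoxymethoxy)benzoate | COC(=O)c1cc(OCOC)cc(OCOC)c1C1OCCO1 | intermediate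
12 | methyl 2-bromo-6-(1,3-dioxolan-2-yl)-3,5-bis(methoxymethoxy)benzoate | COC(=O)c1c(Br)c(OCOC)cc(OCOC)c1C1OCCO1 | intermediate
13 | methyl 2-(1,3-dioxolan-2-yl)-3,5-bis(methoxymethoxy)-6-(3-methylbut-2-en-1-yl)benzoate | COC(=O)c1c(CC=C(C)C)c(OCOC)cc(OCOC)c1C1OCCO1 | intermediate
14 | [2-(1,3-dioxolan-2-yl)-3,5-bis(methoxymethoxy)-6-(3-methylbut-2-en-1-yl)phenyl]methanol | OCc1c(CC=C(C)C)c(OCOC)cc(OCOC)c1C1OCCO1 | intermediate
15 | 2-(1,3-dioxolan-2-yl)-3,5-bis(methoxymethoxy)-6-(3-methylbut-2-en-1-yl)benzaldehyde | O=Cc1c(CC=C(C)C)c(OCOC)cc(OCOC)c1C1OCCO1 | intermediate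
16 | 2-chloro-1,1-dimethoxyethane | COC(OC)CCl | starting material
17 | lithium methoxyacetylide | [Li+].[C-]#COC | intermediate
18 | rac-1-[2-(1,3-dioxolan-2-yl)-3,5-bis(methoxymethoxy)-6-(3-methylbut-2-en-1-yl)phenyl]-3-methoxyprop-2-yn-1-ol | COC#CC(O)c1c(CC=C(C)C)c(OCOC)cc(OCOC)c1C1OCCO1 | intermediate
19 | rac-tert-butyl[(1-Ar-3-methoxyprop-2-yn-1-yl)oxy]dimethylsilane (tert-butyldimethylsilyl ether of 18) | COC#CC(O[Si](C)(C)C(C)(C)C)c1c(CC=C(C)C)c(OCOC)cc(OCOC)c1C1OCCO1 | intermediate
20 | (E)-4-bromo-2-chloro-3-methylbuta-1,3-dien-1-one | O=C=C(Cl)/C(C)=C/Br | intermediate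
21 | 4-[(E)-1-bromoprop-1-en-2-yl]-4-chloro-3-methoxy-2-{Ar[(tert-butyldimethylsilyl)oxy]methyl}cyclobut-2-en-1-one (diastereomer mixture) | O=C1C(C(O[Si](C)(C)C(C)(C)C)c2c(CC=C(C)C)c(OCOC)cc(OCOC)c2C3OCCO3)=C(OC)C1(Cl)/C(C)=C/Br | intermediate
22 | (3Z,5E)-6-bromo-4-chloro-3-methoxy-5-methyl-2-{Ar[(tert-butyldimethylsilyl)oxy]methyl}hexa-1,3,5-trien-1-one (racemic) | O=C=C(C(O[Si](C)(C)C(C)(C)C)c1c(CC=C(C)C)c(OCOC)cc(OCOC)c1C2OCCO2)/C(OC)=C(Cl)\C(C)=C\Br | intermediate
23 | 6-bromo-4-chloro-3-methoxy-5-methyl-2-{Ar[(tert-butyldimethylsilyl)oxy]methyl}cyclohexa-2,4-dien-1-one (diastereomer mixture) | O=C1C(Br)C(C)=C(Cl)C(OC)=C1C(O[Si](C)(C)C(C)(C)C)c1c(CC=C(C)C)c(OCOC)cc(OCOC)c1C2OCCO2 | intermediate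
24 | rac-2-bromo-6-{Ar[(tert-butyldimethylsilyl)oxy]methyl}-4-chloro-5-methoxy-3-methylphenol | COc1c(Cl)c(C)c(Br)c(O)c1C(O[Si](C)(C)C(C)(C)C)c1c(CC=C(C)C)c(OCOC)cc(OCOC)c1C2OCCO2 | intermediate
25 | rac-2-bromo-4-chloro-6-[Ar(hydroxy)methyl]-5-methoxy-3-methylphenol | COc1c(Cl)c(C)c(Br)c(O)c1C(O)c1c(CC=C(C)C)c(OCOC)cc(OCOC)c1C2OCCO2 | intermediate
26 | (3-bromo-5-chloro-2-hydroxy-6-methoxy-4-methylphenyl)[2-(1,3-dioxolan-2-yl)-3,5-bis(methoxymethoxy)-6-(3-methylbut-2-en-1-yl)phenyl]methanone | COc1c(Cl)c(C)c(Br)c(O)c1C(=O)c1c(CC=C(C)C)c(OCOC)cc(OCOC)c1C2OCCO2 | intermediate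
27 | Pestalone G, 2-(3-bromo-5-chloro-2-hydroxy-6-methoxy-4-methylbenzoyl)-4,6-dihydroxy-3-(3-methylbut-2-en-1-yl)benzaldehyde | COc1c(Cl)c(C)c(Br)c(O)c1C(=O)c1c(C=O)c(O)cc(O)c1CC=C(C)C | target

**Count**

Total steps: 16. Longest linear sequence: 13 steps (7 to 27, steps 4–16); the cyclobutenone branch (steps 1–3) joins at step 13.

**Steps most likely to fail**

Step 13 (benzannulation). The (2+2) capture of the ketene at the crowded alkyne may be slow enough for the chloro(vinyl)ketene to oligomerise. Prolonged heating may also cause loss of silanol from the ortho-hydroxybenzyl silyl ether toward a quinone methide. The fallback keeps the same ring construction but builds ring A on the smallest alkyne and joins ring B afterwards by an aryllithium–aldehyde union. It sets out from 6 and 17 and uses 15. Quenching the solution of 17 with water at 0 °C and distilling into a cold trap gives methoxyacetylene F1. Heating 6 with excess F1 (toluene, 80 °C, sealed tube) should give 2-bromo-4-chloro-5-methoxy-3-methylphenol F2 by the same benzannulation. MOMCl and iPr2NEt convert it into 2-bromo-4-chloro-5-methoxy-1-(methoxymethoxy)-3-methylbenzene F3. Lithium 2,2,6,6-tetramethylpiperidide (THF, −78 °C) removes the only ring proton, flanked by OMOM and OMe, to give [3-bromo-5-chloro-6-methoxy-2-(methoxymethoxy)-4-methylphenyl]lithium F4. Addition of F4 to aldehyde 15 gives rac-[3-bromo-5-chloro-6-methoxy-2-(methoxymethoxy)-4-methylphenyl](Ar)methanol F5, and MnO2 oxidises it to [3-bromo-5-chloro-6-methoxy-2-(methoxymethoxy)-4-methylphenyl](Ar)methanone F6. The conditions of step 16 then cleave three MOM ethers and the dioxolane, and the fallback comes back to the route at 27.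

Step 3 (bromide exchange). The exchange may stall at an unfavourable chloride/bromide equilibrium, or ionisation at C4 may scramble halogen between C2 and C4 and open the strained ring. The fallback introduces bromine after ring A exists and sets out from 5. Zinc in acetic acid/TMEDA/ethanol at 0 °C should remove only the allylic, carbonyl-activated C4 chlorine and give 2-chloro-3-methylcyclobut-2-en-1-one F7. Benzannulation of F7 with 19 (toluene, 110 °C) should give rac-2-{Ar[(tert-butyldimethylsilyl)oxy]methyl}-4-chloro-3-methoxy-5-methylphenol F8. Its only ring A C–H is ortho to the free hydroxyl and para to the methoxyl. One equivalent of NBS with catalytic iPr2NH in CH2Cl2 at −78 °C should therefore brominate that position in preference to the MOM-flanked ring B position and the prenyl alkene, and the fallback comes back to the route at 24.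

Step 8 (prenyl coupling). The allyl group may be delivered through its tertiary terminus (reverse-prenyl isomer), and oxidative addition at the di-ortho-substituted bromide may be slow enough for protodebromination to compete. The fallback sets out from 12. Stille coupling with allyltributylstannane (Pd(PPh3)4, DMF, 90 °C), which poses no regiochemical question, gives methyl 2-(1,3-dioxolan-2-yl)-3,5-bis(methoxymethoxy)-6-(prop-2-en-1-yl)benzoate F9. Olefin cross-metathesis with excess 2-methylbut-2-ene (second-generation Grubbs catalyst, RuCl2(=CHPh)(PCy3)(H2IMes), CH2Cl2, 40 °C) then turns the allyl into the prenyl group, and the fallback comes back to the route at 13.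

**Further compounds**

F1 | step 13 | methoxyacetylene | COC#C
F2 | step 13 | 2-bromo-4-chloro-5-methoxy-3-methylphenol | COc1cc(O)c(Br)c(C)c1Cl
F3 | step 13 | 2-bromo-4-chloro-5-methoxy-1-(methoxymethoxy)-3-methylbenzene | COCOc1cc(OC)c(Cl)c(C)c1Br
F4 | step 13 | [3-bromo-5-chloro-6-methoxy-2-(methoxymethoxy)-4-methylphenyl]lithium | COCOc1c([Li])c(OC)c(Cl)c(C)c1Br
F5 | step 13 | rac-[3-bromo-5-chloro-6-methoxy-2-(methoxymethoxy)-4-methylphenyl](Ar)methanol | COCOc1c(Br)c(C)c(Cl)c(OC)c1C(O)c1c(CC=C(C)C)c(OCOC)cc(OCOC)c1C2OCCO2
F6 | step 13 | [3-bromo-5-chloro-6-methoxy-2-(methoxymethoxy)-4-methylphenyl](Ar)methanone | COCOc1c(Br)c(C)c(Cl)c(OC)c1C(=O)c1c(CC=C(C)C)c(OCOC)cc(OCOC)c1C2OCCO2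
F7 | step 3 | 2-chloro-3-methylcyclobut-2-en-1-one | O=C1CC(C)=C1Cl
F8 | step 3 | rac-2-{Ar[(tert-butyldimethylsilyl)oxy]methyl}-4-chloro-3-methoxy-5-methylphenol | COc1c(Cl)c(C)cc(O)c1C(O[Si](C)(C)C(C)(C)C)c1c(CC=C(C)C)c(OCOC)cc(OCOC)c1C2OCCO2
F9 | step 8 | methyl 2-(1,3-dioxolan-2-yl)-3,5-bis(methoxymethoxy)-6-(prop-2-en-1-yl)benzoate | COC(=O)c1c(CC=C)c(OCOC)cc(OCOC)c1C1OCCO1
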